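**Assumption:** the target has no stereocentre and no isolable stereo-axis, so it is achiral and "single enantiomer" needs no stereocontrol. It is delivered as the free hydrogen sulfate as drawn. Compounds 1, 3, 4 and 10 are taken as purchasable.

## Retrosynthetic overview

1. Sulfate last: the aryl hydrogen sulfate comes from the free phenol (bromoiesol A, 13) and SO3·pyridine.
2. The ring-A phenol OH comes from an aryl aldehyde by Baeyer–Villiger (Dakin-type) oxidation. The A–O–B ether comes from SNAr of phenol 9 on 3,5-dibromo-2-fluorobenzaldehyde.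
3. Phenol 9 comes from its methyl ether 7 (BBr3). The B–O–C ether comes from O-arylation of 4,5,6-tribromoguaiacol with a (2,4-dibromophenyl)(trimethoxyphenyl)iodonium salt.
4. All seven bromines are in place before the couplings: ring B by tribromination of guaiacol, rings A and C from dibrominated building blocks.
5. No ring is formed. The three benzene rings are joined in the order C–O–B, then B–O–A.

## Route

**Step 1**
Reactants: 1 guaiacol (2-methoxyphenol)
Product: 2 2,3,4-tribromo-6-methoxyphenol (4,5,6-tribromoguaiacol)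
Conditions: Br2 (3.1 equiv), AcOH, rt → 50 °C
Reagents that add atoms: bromine, BrBr
Why: Electrophilic aromatic bromination takes the positions para and ortho to OH and para to OMe; C3, activated only as an ortho position of OMe, stays free if Br2 is limited to 3 equiv.

**Step 2**
Reactants: 3 2,4-dibromo-1-iodobenzene; 4 1,3,5-trimethoxybenzene
Product: 6 (2,4-dibromophenyl)(2,4,6-trimethoxyphenyl)iodonium tosylate, via 2,4-dibromo-1-[hydroxy(tosyloxy)iodo]benzene 5 (not isolated)
Conditions: mCPBA, TsOH·H2O, MeCN, 77 °C; then 4, 77 °C; Et2O precipitation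
Reagents that add atoms: p-toluenesulfonic acid, Cc1ccc(cc1)S(=O)(=O)O
Why: One-pot oxidation of the aryl iodide to a Koser-type iodane, followed by electrophilic aromatic substitution of the electron-rich trimethoxybenzene on iodine(III), gives the unsymmetrical diaryliodonium salt.

**Step 3**
Reactants: 2 2,3,4-tribromo-6-methoxyphenol; 6 (2,4-dibromophenyl)(2,4,6-trimethoxyphenyl)iodonium tosylate
Product: 7 1,2,3-tribromo-4-(2,4-dibromophenoxy)-5-methoxybenzene
Conditions: K2CO3, MeCN, 60 °C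
Reagents that add atoms: none
Why: Metal-free O-arylation with a diaryliodonium salt (ligand exchange, then ligand coupling) tolerates di-ortho-substituted phenoxides; the electron-poorer, ortho-substituted dibromophenyl group is transferred at its ipso carbon while trimethoxyphenyl acts as the dummy ligand.

**Step 4**
Reactants: 7 1,2,3-tribromo-4-(2,4-dibromophenoxy)-5-methoxybenzene
Product: 9 3,4,5-tribromo-2-(2,4-dibromophenoxy)phenol, via dibromo[3,4,5-tribromo-2-(2,4-dibromophenoxy)phenoxy]borane 8 (not isolated)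
Conditions: BBr3 (3 equiv), CH2Cl2, −78 °C → rt; then H2O
Reagents that add atoms: none
Why: Lewis-acid cleavage of the aryl methyl ether with BBr3 removes only the methyl group; the diaryl ether and the aryl bromides are inert.

**Step 5**
Reactants: 9 3,4,5-tribromo-2-(2,4-dibromophenoxy)phenol; 10 3,5-dibromo-2-fluorobenzaldehyde
Product: 11 3,5-dibromo-2-[3,4,5-tribromo-2-(2,4-dibromophenoxy)phenoxy]benzaldehyde
Conditions: K2CO3, DMAc, 90 °C
Reagents that add atoms: none
Why: SNAr (addition–elimination) at the only activated position, the fluoride ortho to the formyl group; the bromines are meta to CHO and are not displaced, and the temperature is kept below 100 °C to avoid Smiles-type aryl migration in the phenoxide of 9.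

**Step 6**
Reactants: 11 3,5-dibromo-2-[3,4,5-tribromo-2-(2,4-dibromophenoxy)phenoxy]benzaldehyde
Product: 13 3,5-dibromo-2-[3,4,5-tribromo-2-(2,4-dibromophenoxy)phenoxy]phenol (bromoiesol A), via 3,5-dibromo-2-[3,4,5-tribromo-2-(2,4-dibromophenoxy)phenoxy]phenyl formate 12 (not isolated)
Conditions: mCPBA, CH2Cl2, 40 °C; then MeOH, cat. HCl, rt
Reagents that add atoms: m-chloroperoxybenzoic acid (mCPBA), O=C(OO)c1cccc(Cl)c1
Why: Baeyer–Villiger (Dakin-type) oxidation; the ortho-aryloxy group promotes aryl migration to the aryl formate, which is cleaved by acid methanolysis, so the OH sits exactly where the CHO carbon was attached.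

**Step 7**
Reactants: 13 3,5-dibromo-2-[3,4,5-tribromo-2-(2,4-dibromophenoxy)phenoxy]phenol
Product: 15 3,5-dibromo-2-[3,4,5-tribromo-2-(2,4-dibromophenoxy)phenoxy]phenyl hydrogen sulfate (bromoiesol A sulfate), via pyridinium 3,5-dibromo-2-[3,4,5-tribromo-2-(2,4-dibromophenoxy)phenoxy]phenyl sulfate 14 (not isolated)
Conditions: SO3·pyridine (5 equiv), pyridine, 50 °C; then Dowex 50W (H+ form), MeOH/H2O, 0 °C; lyophilise cold
Reagents that add atoms: sulfur trioxide–pyridine complex, O=S(=O)([O-])[n+]1ccccc1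
Why: O-sulfation of the phenol by electrophilic SO3 transfer gives the pyridinium aryl sulfate, and cation exchange to H+ gives the hydrogen sulfate without touching ethers or bromides; no stereocentre is involved.

## Compound list

1 | guaiacol (2-methoxyphenol) | COc1ccccc1O | starting material
2 | 2,3,4-tribromo-6-methoxyphenol (4,5,6-tribromoguaiacol) | COc1cc(Br)c(Br)c(Br)c1O | intermediate
3 | 2,4-dibromo-1-iodobenzene | Brc1ccc(I)c(Br)c1 | starting material
4 | 1,3,5-trimethoxybenzene | COc1cc(OC)cc(OC)c1 | starting material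
5 | 2,4-dibromo-1-[hydroxy(tosyloxy)iodo]benzene | Cc1ccc(cc1)S(=O)(=O)OI(O)c1ccc(Br)cc1Br | intermediate
6 | (2,4-dibromophenyl)(2,4,6-trimethoxyphenyl)iodonium tosylate | COc1cc(OC)c([I+]c2ccc(Br)cc2Br)c(OC)c1.Cc1ccc(cc1)S(=O)(=O)[O-] | intermediate
7 | 1,2,3-tribromo-4-(2,4-dibromophenoxy)-5-methoxybenzene | COc1cc(Br)c(Br)c(Br)c1Oc1ccc(Br)cc1Br | intermediate
8 | dibromo[3,4,5-tribromo-2-(2,4-dibromophenoxy)phenoxy]borane | BrB(Br)Oc1cc(Br)c(Br)c(Br)c1Oc1ccc(Br)cc1Br | intermediate
9 | 3,4,5-tribromo-2-(2,4-dibromophenoxy)phenol | Oc1cc(Br)c(Br)c(Br)c1Oc1ccc(Br)cc1Br | intermediate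
10 | 3,5-dibromo-2-fluorobenzaldehyde | O=Cc1cc(Br)cc(Br)c1F | starting material
11 | 3,5-dibromo-2-[3,4,5-tribromo-2-(2,4-dibromophenoxy)phenoxy]benzaldehyde | O=Cc1cc(Br)cc(Br)c1Oc1cc(Br)c(Br)c(Br)c1Oc1ccc(Br)cc1Br | intermediate
12 | 3,5-dibromo-2-[3,4,5-tribromo-2-(2,4-dibromophenoxy)phenoxy]phenyl formate | O=COc1cc(Br)cc(Br)c1Oc1cc(Br)c(Br)c(Br)c1Oc1ccc(Br)cc1Br | intermediate
13 | 3,5-dibromo-2-[3,4,5-tribromo-2-(2,4-dibromophenoxy)phenoxy]phenol (bromoiesol A) | Oc1cc(Br)cc(Br)c1Oc1cc(Br)c(Br)c(Br)c1Oc1ccc(Br)cc1Br | intermediate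
14 | pyridinium 3,5-dibromo-2-[3,4,5-tribromo-2-(2,4-dibromophenoxy)phenoxy]phenyl sulfate | [O-]S(=O)(=O)Oc1cc(Br)cc(Br)c1Oc1cc(Br)c(Br)c(Br)c1Oc1ccc(Br)cc1Br.c1cc[nH+]cc1 | intermediate
15 | 3,5-dibromo-2-[3,4,5-tribromo-2-(2,4-dibromophenoxy)phenoxy]phenyl hydrogen sulfate (bromoiesol A sulfate) | O=S(=O)(O)Oc1cc(Br)cc(Br)c1Oc1cc(Br)c(Br)c(Br)c1Oc1ccc(Br)cc1Br | target

## Step count and risks

Total step count: 7.
Longest linear sequence: 6 steps (1 → 2 → 7 → 9 → 11 → 13 → 15, steps 1, 3, 4, 5, 6, 7; the branch through step 2 is equally long).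

**Step 3 (O-arylation of a di-ortho-substituted, electron-poor phenoxide).** The risk is slow ligand coupling or aryne-derived regioisomers. The fallback sets out from 2 and comes back to the route at 7. Phenol 2 is reacted in an SNAr with 4-bromo-1-fluoro-2-nitrobenzene (K2CO3, DMF, 80 °C) to give 1,2,3-tribromo-4-(4-bromo-2-nitrophenoxy)-5-methoxybenzene F1. The nitro group is reduced with Fe in AcOH/EtOH at 70 °C to 5-bromo-2-(2,3,4-tribromo-6-methoxyphenoxy)aniline F2. Diazotisation (NaNO2, 48% HBr, MeCN/H2O, 0 °C) gives 5-bromo-2-(2,3,4-tribromo-6-methoxyphenoxy)benzenediazonium bromide F3, which is warmed with CuBr to 60 °C (Sandmeyer bromination) to give 7. Both ortho positions of ring B next to the ether oxygen are substituted, so radical cyclisation to a dibenzofuran is blocked.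

**Step 6 (Baeyer–Villiger on an electron-poor benzaldehyde).** The risk is hydride migration to the benzoic acid instead of aryl migration. The fallback sets out from 9 and comes back to the route at 13; it also replaces step 5 with a more strongly activated SNAr. Phenol 9 is coupled with 1,5-dibromo-2-fluoro-3-nitrobenzene (K2CO3, DMF, 60 °C) to give 1,5-dibromo-3-nitro-2-[3,4,5-tribromo-2-(2,4-dibromophenoxy)phenoxy]benzene F4. Reduction with Fe in AcOH/EtOH gives 3,5-dibromo-2-[3,4,5-tribromo-2-(2,4-dibromophenoxy)phenoxy]aniline F5. Diazotisation (NaNO2, H2SO4, AcOH/H2O, 0 °C) gives 3,5-dibromo-2-[3,4,5-tribromo-2-(2,4-dibromophenoxy)phenoxy]benzenediazonium hydrogen sulfate F6. Copper-mediated hydroxylation (Cu2O with a large excess of Cu(NO3)2, H2O, rt) then gives 13; the excess Cu(II) is there to trap the aryl radical faster than it can cyclise onto the one free ortho C–H of ring B.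

**Step 7 (sulfation and isolation of the free acid).** The risk is incomplete sulfation of a hindered phenol and loss of the sulfate during protonation and purification. The fallback sets out from 13 and comes back to the route at 15. Phenol 13 is treated with 2,2,2-trichloroethyl chlorosulfate (Et3N, DMAP, THF, rt) to give the neutral, chromatographable diester 3,5-dibromo-2-[3,4,5-tribromo-2-(2,4-dibromophenoxy)phenoxy]phenyl 2,2,2-trichloroethyl sulfate F7. Reductive removal of the trichloroethyl group (Zn dust, HCO2NH4, MeOH, rt) gives ammonium 3,5-dibromo-2-[3,4,5-tribromo-2-(2,4-dibromophenoxy)phenoxy]phenyl sulfate F8. Passage through Dowex 50W (H+ form) at 0 °C then gives 15.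

## Further compounds

F1 | step 3 | 1,2,3-tribromo-4-(4-bromo-2-nitrophenoxy)-5-methoxybenzene | COc1cc(Br)c(Br)c(Br)c1Oc1ccc(Br)cc1[N+](=O)[O-]
F2 | step 3 | 5-bromo-2-(2,3,4-tribromo-6-methoxyphenoxy)aniline | COc1cc(Br)c(Br)c(Br)c1Oc1ccc(Br)cc1N
F3 | step 3 | 5-bromo-2-(2,3,4-tribromo-6-methoxyphenoxy)benzenediazonium bromide | COc1cc(Br)c(Br)c(Br)c1Oc1ccc(Br)cc1[N+]#N.[Br-]
F4 | step 6 | 1,5-dibromo-3-nitro-2-[3,4,5-tribromo-2-(2,4-dibromophenoxy)phenoxy]benzene | O=[N+]([O-])c1cc(Br)cc(Br)c1Oc1cc(Br)c(Br)c(Br)c1Oc1ccc(Br)cc1Br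
F5 | step 6 | 3,5-dibromo-2-[3,4,5-tribromo-2-(2,4-dibromophenoxy)phenoxy]aniline | Nc1cc(Br)cc(Br)c1Oc1cc(Br)c(Br)c(Br)c1Oc1ccc(Br)cc1Br
F6 | step 6 | 3,5-dibromo-2-[3,4,5-tribromo-2-(2,4-dibromophenoxy)phenoxy]benzenediazonium hydrogen sulfate | N#[N+]c1cc(Br)cc(Br)c1Oc1cc(Br)c(Br)c(Br)c1Oc1ccc(Br)cc1Br.OS(=O)(=O)[O-]
F7 | step 7 | 3,5-dibromo-2-[3,4,5-tribromo-2-(2,4-dibromophenoxy)phenoxy]phenyl 2,2,2-trichloroethyl sulfate | ClC(Cl)(Cl)COS(=O)(=O)Oc1cc(Br)cc(Br)c1Oc1cc(Br)c(Br)c(Br)c1Oc1ccc(Br)cc1Br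
F8 | step 7 | ammonium 3,5-dibromo-2-[3,4,5-tribromo-2-(2,4-dibromophenoxy)phenoxy]phenyl sulfate | [NH4+].[O-]S(=O)(=O)Oc1cc(Br)cc(Br)c1Oc1cc(Br)c(Br)c(Br)c1Oc1ccc(Br)cc1Br
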